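The readings come from a simulation with made-up constants; the scatter is artificial.

**The runs.** South and north bracket the flask in free catalyst, and starting material and gas phase are the same in the three recipes.

the same everywhere: starting material 1.2 M; gas phase 41 mM (held)
- south: free catalyst 0.7 mol%; run made earlier
- north: free catalyst 2.8 mol%; run made earlier
- flask: free catalyst 1.4 mol%; time 12 min

- south (time / min: target / %): 2.50: 29; 5.00: 44; 8.00: 56; 10.0: 57; 12.0: 59; 15.0: 58
- north (time / min: target / %): 1.00: 18; 3.00: 46; 5.00: 68; 8.00: 82; 12.0: 89; 15.0: 87

(readings scatter by 2 percentage points)

- at the start none of the gas phase is in solution

1. the target standing at 12 min, as a percentage of the starting material charged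
2. the change that raises the amount of target at 12 min, in percent of the starting material charged most ("none" if none brings more than 2 percentage points) (Saturday's / Monday's / Thursday's / none)
3. amount of target at 12 min, in percent of the starting material charged, after Monday's

- Saturday's: doubling the transfer coefficient of the gas phase, all else as stated
- Monday's: doubling the amount of free catalyst, all else as stated
- Thursday's: doubling the saturation concentration of gas phase, all else as stated

**Carried quantity.** Take as reach the minus natural log of the share of the charge not yet target, the ordinate of a first-order plot. The flask's loading lies a factor 2.00 above south and the same factor below north. So the reckoning here assumes a power law in loading and takes, at equal times, the geometric mean of the two reaches, the middle reach 1.40 at 12 min.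

**The curve.** From the first readings, the reckoned reach of the flask starts at 0.165 min⁻¹. On that line the target crosses 0.5 of the charge near 4.20 min. At 5.00 min the mean reach is 0.813, still on the line at 0.825, with target 55.6 %. At 8.00 min it is 1.19, below the line's 1.32, so this reckoning puts the knee between, with target 69.6 %. The readings of south and north stay flat within scatter between 12 min and 15.0 min, so the reckoned level of the flask is 75.4 %.

**The changes.** Monday's flask has the loading of north, which read 89 %. If the rate follows dissolved gas in proportion, Thursday's doubles the reach, more than north's, and gives 93.9 %. Saturday's speeds the gas's arrival and leaves its level, so this reckoning picks Thursday's.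

**The forecast.** It gives 75 %, 88 % and Thursday's: “Thursday's doubles both the transfer driving force and the kinetic rate”.

**The result.** The flask gives 74.1 %, 86.9 % and Thursday's, with Thursday's gaining 15 percentage points, Monday's 13 points and Saturday's 12 points.

    gas phase ⇌ dissolved gas, rate k1*(csat - [dissolved gas]) (kL = 5.00 min⁻¹)
    starting material + dissolved gas + free catalyst → free catalyst + target (k = 2900 M⁻² min⁻¹)
    free catalyst → spent catalyst (k = 0.310 min⁻¹)
    starting material + dissolved gas → uncatalysed product (k = 2.90 M⁻¹ min⁻¹)

**Reach used.** The flask's reach is 1.35 against the carried 1.40. Target at 12 min stands lower because free catalyst dies and because gas crosses with resistance, each a part of the reason: the flask holds 74.1 % of target, without the death 94.4 %, without the resistance 93.2 %. For the same flask read at 3.0 min, south's readings give 32.0 % by interpolation and north read 46 %, so the mean reach gives 38.6 %, and that flask holds 39.3 % of target.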